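**Plan**
- Ring B holds a tertiary α-ketol: carbinol C9, which carries the chloromethyl carbon, sits next to ketone C10. Cutting C9–C10 as an acyloin gives an acyl anion at C10 (an aldehyde) and a ketone at C9, i.e. a keto aldehyde on the quaternary carbon C6.
- Further cuts: C–Cl (back through the spiro-epoxide to a primary silyl ether); the ring A groups C1=CH2, C3–OH and C4–Br (back to a vinylogous ester by silylmethyl addition with carbonyl transposition); C6–C11 (allylation) and C6–C7 (enolate alkylation), back to dimedone and a four-carbon iodide.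
- Forward: ring A comes intact from dimedone. C6 is made quaternary, the two arms are oxidised to the keto aldehyde and masked, ring A is finished, acid unmasks, the carbene benzoin closes ring B, and chloride enters last.
- Ring B is closed after ring A because the C10 ketone would not survive the organometallic addition, the amide base and the hydride that ring A needs.
- Stereochemistry: C6 from the chiral palladium catalyst; C4 from enolate bromination with separation of epimers; C3 from hydride delivery trans to bromine; C9 from the chiral triazolium carbene acting in concert with the chair-like closure.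

Key step: step 14

Remark on numbering: atom labels follow the target. Ring A is C1 (methylidene carbon), C2, C3 (carbinol), C4 (bromide), C5 (CMe2), C6 (spiro); ring B is C6, C7, C8, C9 (carbinol with the CH2X carbon), C10 (ketone), C11. Descriptors in names use these labels; TBDPS = tert-butyldiphenylsilyl.
Assumption: the (R) ligand of step 7 and the (5aS,10bR) triazolium salt of step 14 are assigned by analogy with simple substrates; if either delivers the opposite sense, its mirror image is used.
Remark on descriptors: C6 changes from S to R at step 11 and C9 from R to S at step 17 by CIP priority only; no bond at these atoms is touched.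

**Route**

Step 1
Reactants: 1 2-bromoprop-2-en-1-ol
Product: 2 [(2-bromoprop-2-en-1-yl)oxy](tert-butyl)diphenylsilane
Conditions: TBDPSCl, imidazole, CH2Cl2, 0 °C to rt
Reagents that add atoms: tert-butyl(chloro)diphenylsilane CC(C)(C)[Si](Cl)(c1ccccc1)c1ccccc1
Why: Silylation of a primary allylic alcohol with a silyl chloride and imidazole is routine, and the bulky TBDPS group is chosen because it resists the later aqueous acid and oxygen-to-carbon silyl migration.

Step 2
Reactants: 2 [(2-bromoprop-2-en-1-yl)oxy](tert-butyl)diphenylsilane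
Product: 4 3-{[(tert-butyldiphenylsilyl)oxy]methyl}but-3-en-1-ol, via vinyllithium 3 (not isolated)
Conditions: t-BuLi (2 equiv), Et2O, −78 °C; then oxirane, BF3·OEt2, −78 °C
Reagents that add atoms: oxirane C1CO1
Why: Bromine–lithium exchange gives the 2-lithioallyl ether, which opens BF3-activated oxirane at −78 °C (Lewis acid-assisted epoxide opening by an organolithium) before β-elimination or silyl migration can intervene.

Step 3
Reactants: 4 3-{[(tert-butyldiphenylsilyl)oxy]methyl}but-3-en-1-ol
Product: 5 tert-butyl[(4-iodo-2-methylidenebutyl)oxy]diphenylsilane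
Conditions: I2, PPh3, imidazole, CH2Cl2, 0 °C
Reagents that add atoms: iodine II
Why: Appel-type iodination converts the primary alcohol through its alkoxyphosphonium salt by SN2 displacement and leaves the allylic silyl ether untouched.

Step 4
Reactants: 6 5,5-dimethylcyclohexane-1,3-dione (dimedone)
Product: 7 3-isobutoxy-5,5-dimethylcyclohex-2-en-1-one
Conditions: isobutanol, TsOH·H2O (cat.), toluene, reflux, Dean–Stark
Reagents that add atoms: 2-methylpropan-1-ol CC(C)CO
Why: Acid-catalysed enol etherification of a cyclic 1,3-dione with azeotropic removal of water gives the vinylogous ester, and dimedone delivers ring A with its gem-dimethyl group in place.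

Step 5
Reactants: 7 3-isobutoxy-5,5-dimethylcyclohex-2-en-1-one; 5 tert-butyl[(4-iodo-2-methylidenebutyl)oxy]diphenylsilane
Product: 9 rac-6-(3-{[(TBDPS)oxy]methyl}but-3-en-1-yl)-3-isobutoxy-5,5-dimethylcyclohex-2-en-1-one, via lithium enolate 8 (not isolated)
Conditions: LiN(iPr)2, THF, −78 °C; then 5, −78 °C to rt
Reagents that add atoms: none
Why: Kinetic α′-deprotonation of the vinylogous ester and SN2 alkylation with the primary iodide (Stork–Danheiser alkylation) forms C6–C7 next to the gem-dimethyl carbon; the product is racemic at this stage.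

Step 6
Reactants: 9 rac-6-(3-{[(TBDPS)oxy]methyl}but-3-en-1-yl)-3-isobutoxy-5,5-dimethylcyclohex-2-en-1-one
Product: 11 allyl 2-(3-{[(TBDPS)oxy]methyl}but-3-en-1-yl)-5-isobutoxy-3,3-dimethylcyclohexa-1,5-dien-1-yl carbonate, via lithium enolate 10 (not isolated)
Conditions: LiN(iPr)2, TMEDA, THF, −78 °C; then allyl chloroformate, −78 °C
Reagents that add atoms: allyl chloroformate C=CCOC(Cl)=O
Why: A second α′-deprotonation gives the fully substituted enolate, which the hard chloroformate acylates on oxygen to the allyl enol carbonate; this erases the C6 stereocentre ahead of the enantioselective step.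

Step 7
Reactants: 11 allyl 2-(3-{[(TBDPS)oxy]methyl}but-3-en-1-yl)-5-isobutoxy-3,3-dimethylcyclohexa-1,5-dien-1-yl carbonate
Product: 12 (6S)-6-allyl-6-(3-{[(TBDPS)oxy]methyl}but-3-en-1-yl)-3-isobutoxy-5,5-dimethylcyclohex-2-en-1-one
Conditions: Pd2(dba)3 (2.5 mol%), (R)-4-tert-butyl-2-[2-(diphenylphosphino)phenyl]-4,5-dihydrooxazole (6 mol%), toluene, 30 °C
Reagents that add atoms: none
Why: Zerovalent palladium ionises the enol carbonate, CO2 is lost, and the allyl group is transferred to C6 within the chiral palladium enolate (decarboxylative asymmetric Tsuji–Trost allylation), the phosphinooxazoline ligand selecting the enolate face so that the quaternary C6 is formed as S.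

Step 8
Reactants: 12 (6S)-6-allyl-6-(3-{[(TBDPS)oxy]methyl}but-3-en-1-yl)-3-isobutoxy-5,5-dimethylcyclohex-2-en-1-one
Product: 13 (6S)-3-isobutoxy-5,5-dimethylcyclohex-2-en-1-one carrying at C6 a 2-oxoethyl arm and a 4-[(TBDPS)oxy]-3-oxobutyl arm
Conditions: OsO4 (2 mol%), NaIO4, 2,6-lutidine, dioxane–H2O (3:1), rt
Reagents that add atoms: osmium tetroxide O=[Os](=O)(=O)=O; sodium periodate [Na+].[O-][I](=O)(=O)=O
Why: Lemieux–Johnson oxidation dihydroxylates and cleaves the two unhindered terminal alkenes to the C10 aldehyde and the C9 ketone, while the trisubstituted, hindered push–pull alkene of the vinylogous ester reacts much more slowly.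

Step 9
Reactants: 13 (6S)-3-isobutoxy-5,5-dimethylcyclohex-2-en-1-one carrying at C6 a 2-oxoethyl arm and a 4-[(TBDPS)oxy]-3-oxobutyl arm
Product: 14 (6S)-6-(1,3-dioxolan-2-ylmethyl)-6-[2-(2-{[(TBDPS)oxy]methyl}-1,3-dioxolan-2-yl)ethyl]-3-isobutoxy-5,5-dimethylcyclohex-2-en-1-one
Conditions: (Me3SiOCH2)2, Me3SiOTf (5 mol%), CH2Cl2, −78 to −20 °C
Reagents that add atoms: 1,2-bis(trimethylsilyloxy)ethane C[Si](C)(C)OCCO[Si](C)(C)C
Why: Aprotic silyl triflate-catalysed acetalisation (Noyori conditions) converts the aldehyde and the saturated ketone into dioxolanes but not the conjugated, hindered vinylogous ester carbonyl, and without protic alcohol the isobutyl enol ether is not exchanged.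

Step 10
Reactants: 14 (6S)-6-(1,3-dioxolan-2-ylmethyl)-6-[2-(2-{[(TBDPS)oxy]methyl}-1,3-dioxolan-2-yl)ethyl]-3-isobutoxy-5,5-dimethylcyclohex-2-en-1-one
Product: 16 (6S)-5,5-dimethyl-1-[(trimethylsilyl)methyl]cyclohex-1-en-3-one carrying the two dioxolane arms of 14 at C6, via carbinol adduct 15 (not isolated)
Conditions: Me3SiCH2Li, CeCl3, THF, −78 to 0 °C; then 1 M aq HCl, 0 °C, brief
Reagents that add atoms: (trimethylsilyl)methyllithium [Li]C[Si](C)(C)C
Why: The organocerium reagent adds 1,2 to the hindered C1 carbonyl without enolising it, and brief cold acid ionises the tertiary allylic carbinol and hydrolyses the enol ether (Stork–Danheiser transposition) to the C3 enone, a hydrolysis far faster than that of the dioxolanes or loss of the γ-silyl group.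

Step 11
Reactants: 16 (6S)-5,5-dimethyl-1-[(trimethylsilyl)methyl]cyclohex-1-en-3-one carrying the two dioxolane arms at C6
Product: 18 (4R,6R)-4-bromo-5,5-dimethyl-1-[(trimethylsilyl)methyl]cyclohex-1-en-3-one carrying the two dioxolane arms at C6, via lithium dienolate 17 (not isolated)
Conditions: LiN(iPr)2, THF, −78 °C; then NBS, −78 °C
Reagents that add atoms: N-bromosuccinimide BrN1C(=O)CCC1=O
Why: Kinetic α′-deprotonation at C4 gives the cross-conjugated lithium dienolate, which NBS brominates at C4 (enolate α-halogenation); the two CH2 arms on C6 are expected to give little facial bias, so the (4R) epimer, with bromine cis to the C11 arm, is secured by chromatographic separation.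

Step 12
Reactants: 18 (4R,6R)-4-bromo-5,5-dimethyl-1-[(trimethylsilyl)methyl]cyclohex-1-en-3-one carrying the two dioxolane arms at C6
Product: 19 (3S,4R,6R)-4-bromo-5,5-dimethyl-1-[(trimethylsilyl)methyl]cyclohex-1-en-3-ol carrying the two dioxolane arms at C6
Conditions: iBu2AlH, CH2Cl2, −78 °C
Reagents that add atoms: none
Why: 1,2-Reduction of the enone by the aluminium hydride takes place from the face opposite the pseudoaxial C5 methyl group (equatorial attack), which places the new hydroxyl cis to the equatorial bromine and sets C3 as S.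

Step 13
Reactants: 19 (3S,4R,6R)-4-bromo-5,5-dimethyl-1-[(trimethylsilyl)methyl]cyclohex-1-en-3-ol carrying the two dioxolane arms at C6
Product: 20 (3S,4R,6R)-4-bromo-5,5-dimethyl-1-methylidenecyclohexan-3-ol carrying at C6 a 2-oxoethyl arm and a 4-[(TBDPS)oxy]-3-oxobutyl arm
Conditions: 1 M aq HCl–THF (1:2), rt
Reagents that add atoms: water O
Why: Aqueous acid protonates the allylsilane at C2 and silicon is lost from the β-silyl cation (SE2′ protodesilylation), which fixes the exocyclic C1=CH2 alkene, and the same medium hydrolyses both dioxolanes; the TBDPS ether survives and ionisation of the C3 hydroxyl is held back by the neighbouring bromine.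

Step 14
Reactants: 20 (3S,4R,6R)-4-bromo-5,5-dimethyl-1-methylidenecyclohexan-3-ol carrying at C6 a 2-oxoethyl arm and a 4-[(TBDPS)oxy]-3-oxobutyl arm
Product: 21 (3S,4R,6R,9R)-4-bromo-9-{[(TBDPS)oxy]methyl}-3,9-dihydroxy-5,5-dimethyl-1-methylidenespiro[5.5]undecan-10-one
Conditions: (5aS,10bR)-2-(pentafluorophenyl)-5a,10b-dihydro-4H,6H-indeno[2,1-b][1,2,4]triazolo[4,3-d][1,4]oxazin-2-ium tetrafluoroborate (15 mol%), Et3N (15 mol%), toluene, rt
Reagents that add atoms: none
Why: The triazolylidene formed from the salt and Et3N adds to the aldehyde C10 and proton transfer gives the Breslow intermediate, an acyl anion equivalent that attacks the C9 ketone; collapse of the adduct releases the carbene and leaves the C10 ketone next to the tertiary C9 carbinol. The closest known reaction type is the carbene-catalysed intramolecular crossed aldehyde–ketone benzoin of aliphatic keto aldehydes to six-membered tertiary α-ketols. Ring B closes in a 6-exo-trig mode through a chair-like transition state. The new stereocentre C9 is controlled by the chiral aminoindanol backbone of the carbene, which shields one face of the enaminol; the chair that keeps the CH2OSi group and the CMe2 arm of C6 equatorial leads to the same (9R) isomer, so substrate and catalyst are expected to reinforce each other. The step needs cross-selectivity and benzoin-over-aldol selectivity: only the aldehyde can form a Breslow intermediate, the α-silyloxy ketone is the most electrophilic acceptor within reach of an unstrained ring, and the amine base is too weak to enolise either carbonyl at a competitive rate. The hindered secondary bromide, the free C3 hydroxyl and the isolated alkene are spectators, and the silyl ether keeps the side chain from alkylating the carbene as a chloromethyl ketone would.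

Step 15
Reactants: 21 (3S,4R,6R,9R)-4-bromo-9-{[(TBDPS)oxy]methyl}-3,9-dihydroxy-5,5-dimethyl-1-methylidenespiro[5.5]undecan-10-one
Product: 22 (3S,4R,6R,9R)-4-bromo-3,9-dihydroxy-9-(hydroxymethyl)-5,5-dimethyl-1-methylidenespiro[5.5]undecan-10-one
Conditions: Bu4NF, AcOH, THF, 0 °C to rt
Reagents that add atoms: none
Why: Fluoride cleaves the primary silyl ether, and buffering with AcOH keeps the medium from promoting α-ketol rearrangement or attack on the bromohydrin.

Step 16
Reactants: 22 (3S,4R,6R,9R)-4-bromo-3,9-dihydroxy-9-(hydroxymethyl)-5,5-dimethyl-1-methylidenespiro[5.5]undecan-10-one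
Product: 24 (3S,4R,6R,9R)-spiro-epoxide in which the C9 oxygen and the CH2 carbon form an oxirane (4-bromo-3-hydroxy-5,5-dimethyl-1-methylidene-10-oxo), via primary tosylate 23 (not isolated)
Conditions: TsCl, Et3N, Bu2SnO (5 mol%), CH2Cl2, 0 °C; then DBU, rt
Reagents that add atoms: none
Why: Tin-catalysed sulfonylation selects the primary hydroxyl of the 1,2-diol over the hindered isolated C3 hydroxyl, and the tertiary alkoxide then displaces the tosylate (intramolecular Williamson closure) with the C9–O bond, and so the C9 configuration, untouched.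

Step 17
Reactants: 24 (3S,4R,6R,9R)-spiro-epoxide
Product: 25 (3S,4R,6R,9S)-4-bromo-9-(chloromethyl)-3,9-dihydroxy-5,5-dimethyl-1-methylidenespiro[5.5]undecan-10-one (target CNP0273087.1)
Conditions: LiCl, AcOH, THF, rt
Reagents that add atoms: lithium chloride [Li+].[Cl-]
Why: Chloride opens the epoxide by SN2 at the primary carbon (halohydrin formation), because the other epoxide carbon is fully substituted and deactivated by the adjacent ketone, so the C9 carbinol keeps its configuration.

**Compound list**
1 | 2-bromoprop-2-en-1-ol | OCC(Br)=C | starting material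
2 | [(2-bromoprop-2-en-1-yl)oxy](tert-butyl)diphenylsilane | C=C(Br)CO[Si](c1ccccc1)(c1ccccc1)C(C)(C)C | intermediate
3 | {3-[(tert-butyldiphenylsilyl)oxy]prop-1-en-2-yl}lithium | [Li]C(=C)CO[Si](c1ccccc1)(c1ccccc1)C(C)(C)C | intermediate
4 | 3-{[(tert-butyldiphenylsilyl)oxy]methyl}but-3-en-1-ol | OCCC(=C)CO[Si](c1ccccc1)(c1ccccc1)C(C)(C)C | intermediate
5 | tert-butyl[(4-iodo-2-methylidenebutyl)oxy]diphenylsilane | ICCC(=C)CO[Si](c1ccccc1)(c1ccccc1)C(C)(C)C | intermediate
6 | 5,5-dimethylcyclohexane-1,3-dione (dimedone) | O=C1CC(=O)CC(C)(C)C1 | starting material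
7 | 3-isobutoxy-5,5-dimethylcyclohex-2-en-1-one | CC(C)COC1=CC(=O)CC(C)(C)C1 | intermediate
8 | lithium enolate of 7 (OLi at C1, C1=C6) | [Li]OC1=CC(C)(C)CC(OCC(C)C)=C1 | intermediate
9 | rac-6-(3-{[(TBDPS)oxy]methyl}but-3-en-1-yl)-3-isobutoxy-5,5-dimethylcyclohex-2-en-1-one | O=C1C=C(OCC(C)C)CC(C)(C)C1CCC(=C)CO[Si](c2ccccc2)(c2ccccc2)C(C)(C)C | intermediate
10 | lithium enolate of 9 (OLi at C1, C1=C6 fully substituted) | [Li]OC1=C(CCC(=C)CO[Si](c2ccccc2)(c2ccccc2)C(C)(C)C)C(C)(C)CC(OCC(C)C)=C1 | intermediate
11 | allyl 2-(3-{[(TBDPS)oxy]methyl}but-3-en-1-yl)-5-isobutoxy-3,3-dimethylcyclohexa-1,5-dien-1-yl carbonate | C=CCOC(=O)OC1=C(CCC(=C)CO[Si](c2ccccc2)(c2ccccc2)C(C)(C)C)C(C)(C)CC(OCC(C)C)=C1 | intermediate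
12 | (6S)-6-allyl-6-(3-{[(TBDPS)oxy]methyl}but-3-en-1-yl)-3-isobutoxy-5,5-dimethylcyclohex-2-en-1-one | O=C1C=C(OCC(C)C)CC(C)(C)[C@@]1(CC=C)CCC(=C)CO[Si](c2ccccc2)(c2ccccc2)C(C)(C)C | intermediate
13 | (6S)-3-isobutoxy-5,5-dimethylcyclohex-2-en-1-one with 2-oxoethyl and 4-[(TBDPS)oxy]-3-oxobutyl arms at C6 | O=C1C=C(OCC(C)C)CC(C)(C)[C@@]1(CC=O)CCC(=O)CO[Si](c2ccccc2)(c2ccccc2)C(C)(C)C | intermediate
14 | (6S)-6-(1,3-dioxolan-2-ylmethyl)-6-[2-(2-{[(TBDPS)oxy]methyl}-1,3-dioxolan-2-yl)ethyl]-3-isobutoxy-5,5-dimethylcyclohex-2-en-1-one | O=C1C=C(OCC(C)C)CC(C)(C)[C@@]1(CC2OCCO2)CCC2(CO[Si](c3ccccc3)(c3ccccc3)C(C)(C)C)OCCO2 | intermediate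
15 | (6S)-carbinol adduct: 14 with C1 as C(OH)CH2SiMe3, either configuration at C1 | C[Si](C)(C)CC1(O)C=C(OCC(C)C)CC(C)(C)[C@@]1(CC2OCCO2)CCC2(CO[Si](c3ccccc3)(c3ccccc3)C(C)(C)C)OCCO2 | intermediate
16 | (6S)-5,5-dimethyl-1-[(trimethylsilyl)methyl]cyclohex-1-en-3-one with the two dioxolane arms at C6 | C[Si](C)(C)CC1=CC(=O)CC(C)(C)[C@@]1(CC2OCCO2)CCC2(CO[Si](c3ccccc3)(c3ccccc3)C(C)(C)C)OCCO2 | intermediate
17 | lithium dienolate of 16 (OLi at C3, C3=C4) | C[Si](C)(C)CC1=CC(O[Li])=CC(C)(C)[C@@]1(CC2OCCO2)CCC2(CO[Si](c3ccccc3)(c3ccccc3)C(C)(C)C)OCCO2 | intermediate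
18 | (4R,6R)-4-bromo-5,5-dimethyl-1-[(trimethylsilyl)methyl]cyclohex-1-en-3-one with the two dioxolane arms at C6 | C[Si](C)(C)CC1=CC(=O)[C@H](Br)C(C)(C)[C@@]1(CC2OCCO2)CCC2(CO[Si](c3ccccc3)(c3ccccc3)C(C)(C)C)OCCO2 | intermediate
19 | (3S,4R,6R)-4-bromo-5,5-dimethyl-1-[(trimethylsilyl)methyl]cyclohex-1-en-3-ol with the two dioxolane arms at C6 | C[Si](C)(C)CC1=C[C@H](O)[C@H](Br)C(C)(C)[C@@]1(CC2OCCO2)CCC2(CO[Si](c3ccccc3)(c3ccccc3)C(C)(C)C)OCCO2 | intermediate
20 | (3S,4R,6R)-4-bromo-5,5-dimethyl-1-methylidenecyclohexan-3-ol with 2-oxoethyl and 4-[(TBDPS)oxy]-3-oxobutyl arms at C6 | C=C1C[C@H](O)[C@H](Br)C(C)(C)[C@@]1(CC=O)CCC(=O)CO[Si](c2ccccc2)(c2ccccc2)C(C)(C)C | intermediate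
21 | (3S,4R,6R,9R)-4-bromo-9-{[(TBDPS)oxy]methyl}-3,9-dihydroxy-5,5-dimethyl-1-methylidenespiro[5.5]undecan-10-one | C=C1C[C@H](O)[C@H](Br)C(C)(C)[C@@]12CC[C@@](O)(CO[Si](c3ccccc3)(c3ccccc3)C(C)(C)C)C(=O)C2 | intermediate
22 | (3S,4R,6R,9R)-4-bromo-3,9-dihydroxy-9-(hydroxymethyl)-5,5-dimethyl-1-methylidenespiro[5.5]undecan-10-one | C=C1C[C@H](O)[C@H](Br)C(C)(C)[C@@]12CC[C@@](O)(CO)C(=O)C2 | intermediate
23 | (3S,4R,6R,9R)-primary tosylate of 22 | C=C1C[C@H](O)[C@H](Br)C(C)(C)[C@@]12CC[C@@](O)(COS(=O)(=O)c3ccc(C)cc3)C(=O)C2 | intermediate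
24 | (3S,4R,6R,9R)-spiro-epoxide (oxirane from the C9 oxygen and the CH2 carbon) | C=C1C[C@H](O)[C@H](Br)C(C)(C)[C@@]12CC[C@@]3(CO3)C(=O)C2 | intermediate
25 | (3S,4R,6R,9S)-4-bromo-9-(chloromethyl)-3,9-dihydroxy-5,5-dimethyl-1-methylidenespiro[5.5]undecan-10-one | C=C1C[C@H](O)[C@H](Br)C(C)(C)[C@@]12CC[C@@](O)(CCl)C(=O)C2 | target

**Step count and risks**

Total step count: 17. Longest linear sequence: 16 steps (steps 1–3, then 5–17); the dimedone branch has 14 (steps 4–17).

The three steps most likely to fail:

1. Step 11. Facial selectivity at C4 is likely to be poor, since the only distinction between the two faces of the dienolate is which of two similar CH2 arms on the remote C6 lies pseudoaxial; competing γ-deprotonation at the CH2Si carbon may add to this. The fallback replaces reliance on selectivity by a separation-and-return loop. It sets out from 16 and comes back to 16: the bromination is run as it stands, the (4S,6R)-bromo enone F1 is separated from 18, and F1 is debrominated with Zn dust in AcOH (reductive dehalogenation of an α-bromo ketone). This regenerates 16 for another pass, so material is not lost to the wrong epimer.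

2. Step 14. Base-mediated intramolecular aldol pathways may overtake the benzoin closure, or the facial preferences of catalyst and substrate at C9 may oppose one another. The fallback forms the same C9–C10 bond reductively and sets out from 20. The C3 hydroxyl is silylated (Et3SiCl, imidazole, DMAP) to give the C3 triethylsilyl ether of the keto aldehyde F2. SmI2 (divalent samarium) in THF with t-BuOH at −78 °C, without HMPA so that the bromide is spared, then effects a ketyl–carbonyl pinacol cyclisation to the cis-9,10-diol F3. Here C9 is set by the chair with the CH2OSi group and the CMe2 arm equatorial, and the C10 carbinol is transient. Dess–Martin periodinane oxidises the only free secondary alcohol to give the C3 triethylsilyl ether of the ketol F4. Bu4NF/AcOH then removes both silyl groups, and the route is rejoined at 22.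

3. Step 13. Acid may ionise the allylic C3 hydroxyl with loss of silicon (1,4-elimination to a diene) instead of protonating C2, and long exposure may move the exocyclic alkene into the ring. The fallback removes the leaving-group ability of the C3 oxygen before acid is applied and sets out from 19. Ac2O, DMAP and pyridine give the C3 acetate of the allylsilane F5. The conditions of step 13 then give the C3 acetate of the keto aldehyde F6. The carbene benzoin of step 14 gives the C3 acetate of the ketol F7. K2CO3 in MeOH cleaves the acetate while the side chain is still a silyl ether (so no chlorohydrin is exposed to base), and the route is rejoined at 21.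

Further compounds
F1 | step 11 | (4S,6R)-4-bromo-5,5-dimethyl-1-[(trimethylsilyl)methyl]cyclohex-1-en-3-one with the two dioxolane arms at C6 (C4 epimer of 18) | C[Si](C)(C)CC1=CC(=O)[C@@H](Br)C(C)(C)[C@@]1(CC2OCCO2)CCC2(CO[Si](c3ccccc3)(c3ccccc3)C(C)(C)C)OCCO2
F2 | step 14 | (3S,4R,6R)-C3 triethylsilyl ether of keto aldehyde 20 | C=C1C[C@H](O[Si](CC)(CC)CC)[C@H](Br)C(C)(C)[C@@]1(CC=O)CCC(=O)CO[Si](c2ccccc2)(c2ccccc2)C(C)(C)C
F3 | step 14 | (3S,4R,6R,9R,10R)-4-bromo-9-{[(TBDPS)oxy]methyl}-5,5-dimethyl-1-methylidene-3-[(triethylsilyl)oxy]spiro[5.5]undecane-9,10-diol (cis-diol) | C=C1C[C@H](O[Si](CC)(CC)CC)[C@H](Br)C(C)(C)[C@@]12CC[C@@](O)(CO[Si](c3ccccc3)(c3ccccc3)C(C)(C)C)[C@H](O)C2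
F4 | step 14 | (3S,4R,6R,9R)-C3 triethylsilyl ether of ketol 21 | C=C1C[C@H](O[Si](CC)(CC)CC)[C@H](Br)C(C)(C)[C@@]12CC[C@@](O)(CO[Si](c3ccccc3)(c3ccccc3)C(C)(C)C)C(=O)C2
F5 | step 13 | (3S,4R,6R)-C3 acetate of allylsilane 19 | C[Si](C)(C)CC1=C[C@H](OC(C)=O)[C@H](Br)C(C)(C)[C@@]1(CC2OCCO2)CCC2(CO[Si](c3ccccc3)(c3ccccc3)C(C)(C)C)OCCO2
F6 | step 13 | (3S,4R,6R)-C3 acetate of keto aldehyde 20 | C=C1C[C@H](OC(C)=O)[C@H](Br)C(C)(C)[C@@]1(CC=O)CCC(=O)CO[Si](c2ccccc2)(c2ccccc2)C(C)(C)C
F7 | step 13 | (3S,4R,6R,9R)-C3 acetate of ketol 21 | C=C1C[C@H](OC(C)=O)[C@H](Br)C(C)(C)[C@@]12CC[C@@](O)(CO[Si](c3ccccc3)(c3ccccc3)C(C)(C)C)C(=O)C2
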